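Ring B is disconnected at C5–C6 (eudesmane numbering) of a 15-nor-4-ketone, that is, an intramolecular aldol. With the ketone at C4 of ring A, C5 is enolisable, C6 is the aldol carbinol and C7 lies α to the open-chain aldehyde. One reversible, base-mediated closure therefore forms ring B and lets all three centres settle into the trans-fused, all-equatorial ketol against the single preset centre, quaternary C10. The precursor is 2-isopropyl-4-[(1R)-1-methyl-3-oxocyclohexyl]butanal, used as a C7-epimer mixture and unveiled under neutral conditions by ozonolysis of a vinyl group. C10 comes from a copper-catalysed asymmetric conjugate addition; methylenation and acylation finish the route.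

Key step: step 6

Remark on numbering: eudesmane numbering is used throughout (C4 = ketone or methylene carbon, C5–H, C6–O, C7–isopropyl, C10–C14 methyl).
Remark on the side chain: ring B needs exactly two methylene groups (C8, C9) between C10 and C7; a spacer made by Michael addition of isovaleraldehyde to an acrylate would carry three and close a seven-membered ring, so the chain is built by a Claisen rearrangement that also supplies a vinyl group as the latent C6 aldehyde.
Assumption: (E)-4-methylpent-2-en-1-ol and (E)-4-acetoxycinnamic acid are taken as catalogue compounds.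

Step 1
Reactants: 1 (E)-4-methylpent-2-en-1-ol; 2 triethyl orthoacetate
Product: 4 ethyl 3-isopropylpent-4-enoate (racemic), via ketene acetal 3 (not isolated)
Conditions: EtCO2H (cat.), neat 2 (excess), 140 °C, EtOH distilled off
Reagents that add atoms: none
Why: Johnson–Claisen (orthoester Claisen) rearrangement, in which acid-catalysed exchange and loss of ethanol give ketene acetal 3, whose chair [3,3]-sigmatropic shift forms the future C7–C8 bond at the isopropyl-bearing carbon and liberates the vinyl group; the new centre (future C7) is formed racemic, which is harmless because it is equilibrated in step 6.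

Step 2
Reactants: 4 ethyl 3-isopropylpent-4-enoate
Product: 5 3-isopropylpent-4-en-1-ol (racemic)
Conditions: LiAlH4, Et2O, 0 °C; H2O/NaOH work-up
Reagents that add atoms: none
Why: Hydride reduction of the ester to the primary alcohol with LiAlH4, to which the isolated terminal alkene is inert, so no stereocentre or other group is touched.

Step 3
Reactants: 5 3-isopropylpent-4-en-1-ol
Product: 6 5-bromo-3-isopropylpent-1-ene (racemic)
Conditions: CBr4, PPh3, CH2Cl2, 0 °C
Reagents that add atoms: carbon tetrabromide, BrC(Br)(Br)Br
Why: Appel bromination, in which the alkoxyphosphonium ion is displaced by bromide at the unhindered primary carbon (SN2) under neutral conditions that leave the alkene alone.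

Step 4
Reactants: 6 5-bromo-3-isopropylpent-1-ene; 7 3-methylcyclohex-2-en-1-one
Product: 9 (3R)-3-methyl-3-(3-isopropylpent-4-en-1-yl)cyclohexan-1-one (side-chain epimer mixture), via Grignard reagent 8 (not isolated)
Conditions: Mg, Et2O, rt; then Cu(OTf)2 (3 mol %), chiral imidazolinium chloride (NHC precursor, 4 mol %), 7 added slowly, Et2O, 0 °C; aq NH4Cl
Reagents that add atoms: none
Why: Copper-catalysed asymmetric conjugate addition of a Grignard reagent, in which the carbene–copper complex formed in situ transfers the primary alkyl group of 8 to the β-carbon of the β-methyl enone and the chiral carbene ligand (enantiomer chosen for the R product) differentiates the enone faces to set quaternary C10, while the remote racemic side-chain centre only gives two C7 epimers that converge in step 6.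

Step 5
Reactants: 9 (3R)-3-methyl-3-(3-isopropylpent-4-en-1-yl)cyclohexan-1-one
Product: 11 2-isopropyl-4-[(1R)-1-methyl-3-oxocyclohexyl]butanal (C7 epimer mixture), via secondary ozonide 10 (not isolated)
Conditions: O3, CH2Cl2, −78 °C; then PPh3, −78 °C to rt
Reagents that add atoms: ozone, [O-][O+]=O
Why: Ozonolysis with reductive work-up, in which ozone cleaves the only C=C bond to ozonide 10 and PPh3 reduces it to the aldehyde under neutral conditions, so the saturated ketone survives and the keto aldehyde meets neither acid nor base before the key step.

Step 6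
Reactants: 11 2-isopropyl-4-[(1R)-1-methyl-3-oxocyclohexyl]butanal
Product: 12 6α-hydroxy-15-nor-eudesman-4-one (5S,6S,7S,10R; trans-fused)
Conditions: K2CO3 (0.3 equiv), MeOH, 0 °C to rt, until the isomer ratio is constant; pH 7 buffer
Reagents that add atoms: none
Why: Base-mediated intramolecular aldol addition under thermodynamic control (closest known type: reversible aldol cyclisation of keto aldehydes to decalin ketols): the C4 ketone enolate toward C5 adds to the C6 aldehyde and closes ring B in a 6-(enolexo)-exo-trig mode, whereas the C3 enolate would need an eight-membered bridged ring and addition of the aldehyde enolate to the ketone gives only a crowded tertiary bicyclo[3.3.1] ketol, both of which revert. Because retro-aldol reopens C5–C6 and the free aldehyde enolises at C7, all C5/C6/C7 diastereomers interconvert while C10 stays fixed. C5 is set by the preference for the trans ring fusion (5α-H anti to the 10β-methyl group), C6 by the equatorial 6α-hydroxyl that can hydrogen-bond to the nearly coplanar C4 carbonyl, and C7 by the equatorial 7β-isopropyl group. The step needs this thermodynamic selectivity without dehydration: the equatorial C6–O bond lies near the plane of the C4–C5 enolate and is poorly aligned for β-elimination, and weak base at or below room temperature should keep the conjugated enone from forming. Minor ketols can be returned to the same conditions, and a C5 epimer with the correct C6 and C7 is tolerated because C5 is equilibrated again in step 8.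

Step 7
Reactants: 12 6α-hydroxy-15-nor-eudesman-4-one
Product: 13 6α-(triethylsilyloxy)-15-nor-eudesman-4-one
Conditions: TESOTf, 2,6-lutidine, CH2Cl2, −78 °C
Reagents that add atoms: triethylsilyl trifluoromethanesulfonate, CC[Si](CC)(CC)OS(=O)(=O)C(F)(F)F
Why: Silyl ether formation with a silyl triflate, which silylates the hindered, hydrogen-bonded secondary hydroxyl at low temperature while the weak hindered base neither enolises the ketone nor triggers retro-aldol, so the aldol is locked and no stereocentre changes.

Step 8
Reactants: 13 6α-(triethylsilyloxy)-15-nor-eudesman-4-one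
Product: 14 6α-(triethylsilyloxy)eudesm-4(15)-ene
Conditions: Ph3PCH3Br, KOtBu, THF, 0 °C to 50 °C
Reagents that add atoms: methyltriphenylphosphonium bromide, C[P+](c1ccccc1)(c1ccccc1)c1ccccc1.[Br-]
Why: Wittig methylenation, in which Ph3P=CH2 adds to the C4 ketone and the oxaphosphetane collapses to the exocyclic C4=C15 alkene, while the basic medium equilibrates C5 through the ketone enolate so that any cis-fused ketone is expected to react by way of the trans-fused isomer, after which C5 is fixed as 5α-H.

Step 9
Reactants: 14 6α-(triethylsilyloxy)eudesm-4(15)-ene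
Product: 15 eudesm-4(15)-en-6α-ol
Conditions: TBAF, THF, rt
Reagents that add atoms: none
Why: Fluoride-mediated desilylation, driven by the strong Si–F bond, which frees the C6 hydroxyl without touching the non-conjugated exocyclic alkene or any stereocentre.

Step 10
Reactants: 15 eudesm-4(15)-en-6α-ol; 16 (E)-4-acetoxycinnamic acid
Product: 18 eudesm-4(15)-en-6α-yl (E)-3-(4-acetoxyphenyl)prop-2-enoate, via acid chloride 17 (not isolated)
Conditions: 16, (COCl)2, DMF (cat.), CH2Cl2, 0 °C to rt, evaporate; then 15, Et3N, DMAP, CH2Cl2, 0 °C to rt
Reagents that add atoms: none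
Why: Acylation through the acid chloride with nucleophilic catalysis, in which the acylpyridinium ion from 17 and DMAP esterifies the hindered equatorial C6 alcohol with retention at C6, the phenol being masked as its acetate so that it cannot compete.

Step 11
Reactants: 18 eudesm-4(15)-en-6α-yl (E)-3-(4-acetoxyphenyl)prop-2-enoate
Product: 19 eudesm-4(15)-en-6α-yl (E)-3-(4-hydroxyphenyl)prop-2-enoate (target)
Conditions: pyrrolidine, CH2Cl2, 0 °C to rt
Reagents that add atoms: none
Why: Chemoselective aminolysis of the aryl acetate, since pyrrolidine attacks the activated phenolic ester far faster than the hindered, conjugated secondary alkyl cinnamate, so the phenol is freed without ester cleavage, alkene migration or epimerisation.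

Compound list
1 | (E)-4-methylpent-2-en-1-ol | CC(C)/C=C/CO | starting material
2 | triethyl orthoacetate | CCOC(C)(OCC)OCC | starting material
3 | 1-ethoxy-1-[(E)-4-methylpent-2-en-1-yloxy]ethene (ketene acetal) | C=C(OCC)OC/C=C/C(C)C | intermediate (not isolated)
4 | ethyl 3-isopropylpent-4-enoate, racemic | CCOC(=O)CC(C(C)C)C=C | intermediate
5 | 3-isopropylpent-4-en-1-ol, racemic | OCCC(C(C)C)C=C | intermediate
6 | 5-bromo-3-isopropylpent-1-ene, racemic | BrCCC(C(C)C)C=C | intermediate
7 | 3-methylcyclohex-2-en-1-one | CC1=CC(=O)CCC1 | starting material
8 | (3-isopropylpent-4-en-1-yl)magnesium bromide | C=CC(C(C)C)CC[Mg]Br | intermediate (not isolated)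
9 | (3R)-3-methyl-3-(3-isopropylpent-4-en-1-yl)cyclohexan-1-one, epimer mixture at the side-chain CH | C=CC(C(C)C)CC[C@@]1(C)CCCC(=O)C1 | intermediate
10 | (3R)-3-methyl-3-[4-methyl-3-(1,2,4-trioxolan-3-yl)pentyl]cyclohexan-1-one (secondary ozonide) | C1OC(OO1)C(C(C)C)CC[C@@]2(C)CCCC(=O)C2 | intermediate (not isolated)
11 | 2-isopropyl-4-[(1R)-1-methyl-3-oxocyclohexyl]butanal, C7 (butanal C2) epimer mixture; the 2S epimer maps directly onto 12 | O=CC(C(C)C)CC[C@@]1(C)CCCC(=O)C1 | intermediate
12 | 6α-hydroxy-15-nor-eudesman-4-one; (4aR,7S,8S,8aS)-8-hydroxy-4a-methyl-7-(propan-2-yl)octahydronaphthalen-1(2H)-one; trans-fused, 5α-H, 6α-OH and 7β-isopropyl equatorial, 10β-methyl | O=C1CCC[C@]2(C)CC[C@@H](C(C)C)[C@H](O)[C@@H]12 | intermediate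
13 | 6α-(triethylsilyloxy)-15-nor-eudesman-4-one (5S,6S,7S,10R) | O=C1CCC[C@]2(C)CC[C@@H](C(C)C)[C@H](O[Si](CC)(CC)CC)[C@@H]12 | intermediate
14 | 6α-(triethylsilyloxy)eudesm-4(15)-ene (5S,6S,7S,10R) | C=C1CCC[C@]2(C)CC[C@@H](C(C)C)[C@H](O[Si](CC)(CC)CC)[C@@H]12 | intermediate
15 | eudesm-4(15)-en-6α-ol (5S,6S,7S,10R) | C=C1CCC[C@]2(C)CC[C@@H](C(C)C)[C@H](O)[C@@H]12 | intermediate
16 | (E)-4-acetoxycinnamic acid | CC(=O)Oc1ccc(/C=C/C(=O)O)cc1 | starting material
17 | (E)-4-acetoxycinnamoyl chloride | CC(=O)Oc1ccc(/C=C/C(=O)Cl)cc1 | intermediate (not isolated)
18 | eudesm-4(15)-en-6α-yl (E)-3-(4-acetoxyphenyl)prop-2-enoate | C=C1CCC[C@]2(C)CC[C@@H](C(C)C)[C@H](OC(=O)/C=C/c3ccc(OC(C)=O)cc3)[C@@H]12 | intermediate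
19 | (1S,2S,4aR,8aS)-4a-methyl-8-methylidene-2-(propan-2-yl)decahydronaphthalen-1-yl (2E)-3-(4-hydroxyphenyl)prop-2-enoate | C=C1CCC[C@]2(C)CC[C@@H](C(C)C)[C@H](OC(=O)/C=C/c3ccc(O)cc3)[C@@H]12 | target

Total step count: 11. Longest linear sequence: 11 steps (1 to 19); 16 enters in step 10.

Steps most likely to fail

Step 6. What may go wrong: β-elimination of water from the aldol is irreversible and may drain the equilibrating ketols to the conjugated enone, or equilibration may stop short of the trans-fused all-equatorial isomer. The fallback sets out from 11 and comes back at 12. The condensation is driven to completion on purpose (KOH, MeOH, reflux) to give (7S,10R)-15-nor-eudesm-5-en-4-one F1, whose C7 still equilibrates through the extended enolate. Weitz–Scheffer epoxidation (H2O2, NaOH, MeOH, 0 °C), expected on the α-face away from the axial C10 methyl group, should give 5α,6α-epoxy-15-nor-eudesman-4-one F2. Reductive cleavage of the Cα–O bond of the epoxy ketone with SmI2 (THF/MeOH, −78 °C) should then deliver ketol 12 with the C6–O bond untouched, a C5 epimer being corrected in step 8.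

Step 8. What may go wrong: the basic ylide may enolise the hindered C4 ketone faster than it adds, and the enolate may expel the C6 silanolate by β-elimination. The fallback sets out from 13 and comes back at 14. The weakly basic organocerium reagent from Me3SiCH2Li and CeCl3 (THF, −78 °C) should add to C4 to give 15-(trimethylsilyl)-6α-(triethylsilyloxy)eudesman-4-ol F3 (either C4 epimer), and KH (THF, rt) then effects Peterson elimination to 14. This sequence does not epimerise C5 and therefore needs trans-fused 13.

Step 4. What may go wrong: poor facial discrimination or competing 1,2-addition when the γ-branched Grignard reagent is transferred to the β,β-disubstituted enone. The fallback sets out from 6 and comes back at 9. Grignard reagent 8 is added instead to 3-ethoxycyclohex-2-en-1-one (Et2O, 0 °C) to give 3-ethoxy-1-(3-isopropylpent-4-en-1-yl)cyclohex-2-en-1-ol F4. On work-up with aqueous HCl this loses ethanol with carbonyl transposition (Stork–Danheiser) to 3-(3-isopropylpent-4-en-1-yl)cyclohex-2-en-1-one F5. Copper-catalysed asymmetric conjugate addition of Me3Al (monovalent copper thiophene-2-carboxylate Cu(O2CC4H3S), chiral phosphoramidite, Et2O, −30 °C), an established way of adding a methyl group to 3-alkylcyclohexenones, then sets C10 by methyl transfer and gives 9.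

Further compounds
F1 | step 6 | (7S,10R)-15-nor-eudesm-5-en-4-one | O=C1CCC[C@]2(C)CC[C@@H](C(C)C)C=C12
F2 | step 6 | 5α,6α-epoxy-15-nor-eudesman-4-one (7β-isopropyl, 10β-methyl) | O=C1CCC[C@]2(C)CC[C@@H](C(C)C)[C@@H]3O[C@]123
F3 | step 8 | 15-(trimethylsilyl)-6α-(triethylsilyloxy)eudesman-4-ol (C4 epimers) | C[Si](C)(C)CC1(O)CCC[C@]2(C)CC[C@@H](C(C)C)[C@H](O[Si](CC)(CC)CC)[C@@H]12
F4 | step 4 | 3-ethoxy-1-(3-isopropylpent-4-en-1-yl)cyclohex-2-en-1-ol | CCOC1=CC(O)(CCC(C(C)C)C=C)CCC1
F5 | step 4 | 3-(3-isopropylpent-4-en-1-yl)cyclohex-2-en-1-one | C=CC(C(C)C)CCC1=CC(=O)CCC1
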